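**Retrosynthetic overview**
1. Target 14 ⇒ tert-butyl ester 13; the acid-labile ester is cleaved last.
2. Key disconnection: the depside C(aryl)–O bond of 13 ⇒ ring A carboxylic acid 6 (as O-nucleophile) + the lone unhindered C–H of ring B arene 11, via boronate 12.
3. 6 ⇒ 2-hydroxy-4-methoxybenzoic acid 4 + sulfoxonium ylide 3 (C–H annulation to isocoumarin 5, reopened by hydroxide); 3 ⇒ 1 + 2.
4. 11 ⇒ 2-methoxy-6-methylbenzoic acid 7 (tert-butyl ester 8, lateral lithiation, 1-iodobutane 9).
5. Both benzene rings are bought; the only ring formed is the transient pyranone of 5, which is opened again in the same step.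

Assumption: the target has no stereocentre and is a single achiral compound, so no step has to set configuration.

**Route**

Step 1
Reactants: 1 butanoyl chloride; 2 trimethylsulfoxonium iodide
Product: 3 1-[dimethyl(oxo)-λ6-sulfanylidene]pentan-2-one
Conditions: 2 (3.0 equiv), KOtBu (3.0 equiv), THF, reflux, 2 h; then 1 (1.0 equiv), 0 °C to rt, 2 h
Reagents that add atoms: none
Why: Acylation of dimethylsulfoxonium methylide (Corey–Chaykovsky reagent) by the acid chloride, with a second equivalent of methylide deprotonating the adduct to the stabilised β-keto sulfoxonium ylide.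

Step 2
Reactants: 4 2-hydroxy-4-methoxybenzoic acid; 3 1-[dimethyl(oxo)-λ6-sulfanylidene]pentan-2-one
Product: 6 2-hydroxy-4-methoxy-6-(2-oxopentyl)benzoic acid, via isocoumarin 5 (not isolated)
Conditions: 3 (1.5 equiv), [Cp*RhCl2]2 (2.5 mol %), AgSbF6 (10 mol %), NaOAc (30 mol %), HFIP, 60 °C, 16 h; evaporate; 2 M aq NaOH (5 equiv), MeOH, 50 °C, 2 h; wash with MTBE; 1 M HCl to pH 2, 0 °C, extract
Reagents that add atoms: sodium hydroxide [Na+].[OH-]
Why: Carboxylate-directed C–H activation by trivalent rhodium at the only free ortho position (C6), carbene formation from the ylide with loss of DMSO, migratory insertion and lactonisation give isocoumarin 5 (known benzoic acid/sulfoxonium ylide annulation), and classical alkaline opening of the enol lactone gives the keto acid, purified by acid–base extraction.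

Step 3
Reactants: 7 2-methoxy-6-methylbenzoic acid
Product: 8 tert-butyl 2-methoxy-6-methylbenzoate
Conditions: tert-butyl 2,2,2-trichloroacetimidate (2.0 equiv), BF3·OEt2 (10 mol %), CH2Cl2/cyclohexane, rt, 16 h
Reagents that add atoms: tert-butyl 2,2,2-trichloroacetimidate CC(C)(C)OC(=N)C(Cl)(Cl)Cl
Why: Acid-catalysed trichloroacetimidate esterification alkylates the carboxyl oxygen with a tert-butyl cation, so the 2,6-disubstitution that blocks acyl attack does not matter.

Step 4
Reactants: 8 tert-butyl 2-methoxy-6-methylbenzoate; 9 1-iodobutane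
Product: 11 tert-butyl 2-methoxy-6-pentylbenzoate, via benzylic lithium species 10 (not isolated)
Conditions: LiN(iPr)2 (LDA, 1.15 equiv), THF, −78 °C, 30 min; then 9 (1.3 equiv), DMPU (2 equiv), −78 to 0 °C
Reagents that add atoms: none
Why: Lateral lithiation of an ortho-toluate ester gives the ester-conjugated benzylic anion (the tert-butyl ester resists self-condensation), which is alkylated by the primary iodide in an SN2 reaction.

Step 5
Reactants: 11 tert-butyl 2-methoxy-6-pentylbenzoate; 6 2-hydroxy-4-methoxy-6-(2-oxopentyl)benzoic acid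
Product: 13 tert-butyl 4-{[2-hydroxy-4-methoxy-6-(2-oxopentyl)benzoyl]oxy}-2-methoxy-6-pentylbenzoate, via aryl pinacolboronate 12 (not isolated)
Conditions: 11 (1.3 equiv), B2pin2 (1.3 equiv), [Ir(OMe)(cod)]2 (1.5 mol %), 4,4'-di-tert-butyl-2,2'-bipyridine (3 mol %), THF, 80 °C, 12 h; volatiles removed in vacuo; then 6 (1.0 equiv), Cu(OTf)2 (20 mol %), 2,6-lutidine (1.2 equiv), powdered 4 Å MS, MeCN, dry O2 (1 atm), 35 °C, 24 h
Reagents that add atoms: none
Why: Proposed new method: a one-pot sterically governed arene C–H borylation followed by aerobic copper-catalysed acyloxylation of the crude aryl pinacolboronate by a free keto salicylic acid; the Ir/bipyridine catalyst borylates the only ring C–H of 11 without an ortho substituent (C4), the carboxylate of 6 binds divalent copper and bridges to boron for transmetalation, oxidation by a second divalent copper/O2 gives an aryl trivalent copper carboxylate, and C(aryl)–O reductive elimination forms the depside ester; because the carboxyl carbon of 6 is never activated, the 2-oxopentyl enol cannot lactonise to isocoumarin 5, and the hydrogen-bonded 2-OH is not deprotonated by lutidine; the closest known reaction type is the Chan–Lam O-arylation of carboxylic acids with arylboronic acids, together with one-pot Ir borylation/Cu coupling sequences used for ethers and amines.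

Step 6
Reactants: 13 tert-butyl 4-{[2-hydroxy-4-methoxy-6-(2-oxopentyl)benzoyl]oxy}-2-methoxy-6-pentylbenzoate
Product: 14 4-{[2-hydroxy-4-methoxy-6-(2-oxopentyl)benzoyl]oxy}-2-methoxy-6-pentylbenzoic acid (CNP0110448.0)
Conditions: TFA/CH2Cl2 (1:4), 0 °C, 1.5 h; cold evaporation with toluene
Reagents that add atoms: none
Why: Acidolysis of the tert-butyl ester by loss of the tert-butyl cation as isobutene (AAL1 cleavage) is fast for this hindered electron-rich benzoate at 0 °C, where the aryl ester, ketone and phenol are left alone.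

**Compound list**
1 | butanoyl chloride | CCCC(=O)Cl | starting material
2 | trimethylsulfoxonium iodide | C[S+](C)(C)=O.[I-] | starting material
3 | 1-[dimethyl(oxo)-λ6-sulfanylidene]pentan-2-one | CCCC(=O)C=S(C)(C)=O | intermediate
4 | 2-hydroxy-4-methoxybenzoic acid | COc1ccc(C(=O)O)c(O)c1 | starting material
5 | 8-hydroxy-6-methoxy-3-propyl-1H-isochromen-1-one (isocoumarin) | CCCC1=Cc2cc(OC)cc(O)c2C(=O)O1 | intermediate
6 | 2-hydroxy-4-methoxy-6-(2-oxopentyl)benzoic acid | CCCC(=O)Cc1cc(OC)cc(O)c1C(=O)O | intermediate
7 | 2-methoxy-6-methylbenzoic acid | COc1cccc(C)c1C(=O)O | starting material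
8 | tert-butyl 2-methoxy-6-methylbenzoate | COc1cccc(C)c1C(=O)OC(C)(C)C | intermediate
9 | 1-iodobutane | CCCCI | starting material
10 | {[2-(tert-butoxycarbonyl)-3-methoxyphenyl]methyl}lithium (benzylic lithium species) | [Li]Cc1cccc(OC)c1C(=O)OC(C)(C)C | intermediate
11 | tert-butyl 2-methoxy-6-pentylbenzoate | CCCCCc1cccc(OC)c1C(=O)OC(C)(C)C | intermediate
12 | tert-butyl 2-methoxy-6-pentyl-4-(4,4,5,5-tetramethyl-1,3,2-dioxaborolan-2-yl)benzoate (aryl pinacolboronate) | CCCCCc1cc(B2OC(C)(C)C(C)(C)O2)cc(OC)c1C(=O)OC(C)(C)C | intermediate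
13 | tert-butyl 4-{[2-hydroxy-4-methoxy-6-(2-oxopentyl)benzoyl]oxy}-2-methoxy-6-pentylbenzoate | CCCCCc1cc(OC(=O)c2c(O)cc(OC)cc2CC(=O)CCC)cc(OC)c1C(=O)OC(C)(C)C | intermediate
14 | 4-{[2-hydroxy-4-methoxy-6-(2-oxopentyl)benzoyl]oxy}-2-methoxy-6-pentylbenzoic acid | CCCCCc1cc(OC(=O)c2c(O)cc(OC)cc2CC(=O)CCC)cc(OC)c1C(=O)O | target

**Totals**
Total step count: 6.
Longest linear sequence: 4 steps (1 → 2 → 5 → 6, or 3 → 4 → 5 → 6).

**Three steps most likely to fail, with fallbacks**

Step 2. The hydrogen-bonded 2-OH of 4 could undergo O–H insertion with the rhodium carbene, or conversion could stall, leaving 4 that is hard to separate from 6. The fallback uses lateral-lithiation chemistry; it sets out from 1 and comes back to the route at 6. Butanoyl chloride 1 is treated with N,O-dimethylhydroxylamine hydrochloride and pyridine in CH2Cl2 at 0 °C to give N-methoxy-N-methylbutanamide F1. Purchased methyl 2-hydroxy-4-methoxy-6-methylbenzoate is deprotonated with LiN(iPr)2 (3.2 equiv, THF, −78 °C) to the phenoxide/benzylic dianion and acylated with F1 to give methyl 2-hydroxy-4-methoxy-6-(2-oxopentyl)benzoate F2. Saponification of F2 (2 M NaOH, MeOH, 50 °C, then HCl at 0 °C) gives 6; any 5 formed by lactonisation is opened in the same operation.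

Step 5 (the proposed new step). Possible failures are slow boron-to-copper transmetalation of the pinacol ester, oxidation of 12 to the phenol, O-arylation at the salicylic OH, copper/O2 oxidation of the benzylic ketone methylene, and base-promoted loss of the ring B phenol from 13 with formation of 5. The fallback uses known chemistry and keeps the carboxylate as the nucleophile; it sets out from 11 and comes back at 13. Arene 11 is borylated as in the first stage and 12 is isolated by filtration through silica. Ipso-bromination of 12 with CuBr2 (3 equiv) in MeOH/H2O at 80 °C gives tert-butyl 4-bromo-2-methoxy-6-pentylbenzoate F3. F3 is coupled with 6 by the known nickel/photoredox esterification of aryl bromides with carboxylic acids (NiBr2·glyme 5 mol %, 4,4'-di-tert-butyl-2,2'-bipyridine, Ir(ppy)3 1 mol %, N-tert-butylisopropylamine, DMF, blue LEDs, rt) to give 13.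

Step 6. TFA could promote attack of the ketone enol on the aryl ester (isocoumarin 5 plus the ring B phenol) or tert-butylation of ring A. The fallback moves the acid treatment ahead of the depside bond and ends with a neutral hydrogenolysis; it sets out from 12 (isolated) and comes back at 14. Treating 12 with TFA/CH2Cl2 at rt gives 2-methoxy-6-pentyl-4-(4,4,5,5-tetramethyl-1,3,2-dioxaborolan-2-yl)benzoic acid F4. Benzyl bromide and KHCO3 in DMF at rt give benzyl 2-methoxy-6-pentyl-4-(4,4,5,5-tetramethyl-1,3,2-dioxaborolan-2-yl)benzoate F5. Copper coupling of F5 with 6 under the second-stage conditions of step 5 gives benzyl 4-{[2-hydroxy-4-methoxy-6-(2-oxopentyl)benzoyl]oxy}-2-methoxy-6-pentylbenzoate F6. Hydrogenolysis of F6 (H2 1 atm, Pd/C (10 wt % Pd on carbon), EtOAc, rt) gives 14.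

**Further compounds**
F1 | step 2 | N-methoxy-N-methylbutanamide | CCCC(=O)N(C)OC
F2 | step 2 | methyl 2-hydroxy-4-methoxy-6-(2-oxopentyl)benzoate | CCCC(=O)Cc1cc(OC)cc(O)c1C(=O)OC
F3 | step 5 | tert-butyl 4-bromo-2-methoxy-6-pentylbenzoate | CCCCCc1cc(Br)cc(OC)c1C(=O)OC(C)(C)C
F4 | step 6 | 2-methoxy-6-pentyl-4-(4,4,5,5-tetramethyl-1,3,2-dioxaborolan-2-yl)benzoic acid | CCCCCc1cc(B2OC(C)(C)C(C)(C)O2)cc(OC)c1C(=O)O
F5 | step 6 | benzyl 2-methoxy-6-pentyl-4-(4,4,5,5-tetramethyl-1,3,2-dioxaborolan-2-yl)benzoate | CCCCCc1cc(B2OC(C)(C)C(C)(C)O2)cc(OC)c1C(=O)OCc1ccccc1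
F6 | step 6 | benzyl 4-{[2-hydroxy-4-methoxy-6-(2-oxopentyl)benzoyl]oxy}-2-methoxy-6-pentylbenzoate | CCCCCc1cc(OC(=O)c2c(O)cc(OC)cc2CC(=O)CCC)cc(OC)c1C(=O)OCc1ccccc1
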